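**Plan**
- Retrosynthesis cuts the three biaryl bonds: the central naphthalene C-2–C-2' bond, then isoquinoline C-5 to naphthalene C-4 on one half and to C-5' on the other (naphthalen-1-ol numbering). This leaves one tetrahydroisoquinoline boronate 16 (used twice) and one naphthol 24 (used twice).
- In each heterocycle N-2 lies between C-1 (bonded to aromatic C-8a) and the methyl-bearing C-3, and C-4 closes the ring at C-4a. Without N-2 these atoms are the five-membered ring of a 2-methylindan-1-one, so the six-membered N-ring is made by Schmidt insertion of nitrogen into the C(=O)–CH(CH3) bond of indanone 8.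
- Forward, heterocycle: auxiliary alkylation, Friedel–Crafts closure of the indanone (Br blocks the para position and later serves as coupling handle), ring expansion, C-1 methyl through the activated lactam, trans reduction, O/N-benzylation, borylation.
- Forward, naphthalene: the phenolic ring of 24 is built from an open-chain o-allylbenzamide by anionic benzannulation. Ortho-bromination, then chlorination at C-4 (free OH) or C-5 (benzyl ether) gives the two halves; Br-selective Suzuki coupling, double Suzuki coupling at both chlorides and hydrogenolysis finish the route.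
- Stereochemistry: C-3 comes from the oxazolidinone-controlled alkylation and is carried with retention through the 1,2-shift; C-1 is set by C-3-controlled hydride addition to imine 12.

Key step: step 4

Assumption: the SMILES defines only the four carbon stereocentres (1R,3R in both heterocycles) and no biaryl axis, so the route controls these four centres; the hindered isoquinoline–naphthalene axes are expected to form as atropisomers that all correspond to the given SMILES and can be separated by chromatography at 32 or 33 if one is wanted.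

**Step 1**
Reactants: 1 (4S)-4-benzyl-3-propanoyl-1,3-oxazolidin-2-one; 2 1-bromo-2-(bromomethyl)-4-methoxybenzene
Product: 4 (4S)-4-benzyl-3-[(2R)-3-(2-bromo-5-methoxyphenyl)-2-methylpropanoyl]-1,3-oxazolidin-2-one, via sodium enolate 3 (not isolated)
Conditions: NaN(SiMe3)2, THF, −78 °C; then 2, −78 → −20 °C
Reagents that add atoms: none
Why: Evans alkylation, in which the chelated (Z)-enolate 3 should be attacked by the benzylic bromide on the face opposite the 4-benzyl group of the (S)-auxiliary, setting the new α-centre as (R).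

**Step 2**
Reactants: 4 (4S)-4-benzyl-3-[(2R)-3-(2-bromo-5-methoxyphenyl)-2-methylpropanoyl]-1,3-oxazolidin-2-one
Product: 6 (2R)-3-(2-bromo-5-methoxyphenyl)-2-methylpropanoic acid, via lithium peroxycarboxylate 5 (not isolated)
Conditions: LiOH, H2O2, THF/H2O, 0 °C; then Na2SO3 (aq), HCl
Reagents that add atoms: hydrogen peroxide, OO
Why: Hydroperoxide attacks the exocyclic imide carbonyl selectively (standard auxiliary cleavage), sulfite reduces peracid salt 5, and the mild conditions should leave the α-centre intact.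

**Step 3**
Reactants: 6 (2R)-3-(2-bromo-5-methoxyphenyl)-2-methylpropanoic acid
Product: 8 (2R)-4-bromo-7-methoxy-2-methyl-2,3-dihydro-1H-inden-1-one, via acid chloride 7 (not isolated)
Conditions: (COCl)2, DMF (cat.), CH2Cl2, 0 °C → rt; then AlCl3, CH2Cl2, −10 → 0 °C
Reagents that add atoms: none
Why: Intramolecular Friedel–Crafts acylation, in which bromine blocks the ortho position para to OMe so the acylium ion can only close the five-membered ring at the carbon ortho to OMe, and the base-free, cold conditions should preserve the α-centre.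

**Step 4**
Reactants: 8 (2R)-4-bromo-7-methoxy-2-methyl-2,3-dihydro-1H-inden-1-one
Product: 10 (3R)-5-bromo-8-methoxy-3-methyl-3,4-dihydroisoquinolin-1(2H)-one, via azidohydrin 9 (not isolated)
Conditions: NaN3, MeSO3H, CH2Cl2, 0 °C → rt
Reagents that add atoms: sodium azide, [Na+].[N-]=[N+]=[N-]
Why: Schmidt reaction: HN3 formed in the flask adds to the protonated ketone to give azidohydrin 9, which loses water and then N2 while the C-1–C-2 bond migrates to nitrogen, and hydration of the resulting cyclic imidate cation gives the lactam. The closest known reaction type is the Schmidt ring expansion of indan-1-ones to 3,4-dihydroisoquinolin-1(2H)-ones. No ring is closed; the five-membered carbocycle is enlarged to the six-membered lactam by a 1,2-shift of carbon to electron-deficient nitrogen, which places N between C-1 and the former C-2. No stereocentre is created: the (R)-centre at C-2 migrates suprafacially with retention and becomes C-3 of the isoquinoline, still (R). The step needs alkyl over aryl migration, which is expected because a bridging aryl group would require a strained spiro three-membered transition state on the five-membered ring, the migrating carbon is secondary and the aryl ring carries an inductively withdrawing bromine; configurational integrity rests on slow enolisation of the protonated aryl ketone at 0 °C in a medium without an effective base.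

**Step 5**
Reactants: 10 (3R)-5-bromo-8-methoxy-3-methyl-3,4-dihydroisoquinolin-1(2H)-one
Product: 12 (3R)-5-bromo-8-methoxy-1,3-dimethyl-3,4-dihydroisoquinoline, via imidoyl triflate 11 (not isolated)
Conditions: Tf2O, 2-fluoropyridine, CH2Cl2, −78 → 0 °C; then MeMgBr, −78 °C → rt
Reagents that add atoms: methylmagnesium bromide, C[Mg]Br
Why: Electrophilic amide activation, in which O-triflation of the secondary lactam gives imidoyl triflate 11 and the Grignard reagent adds with loss of triflate to give the cyclic ketimine (activated-amide ketimine synthesis); C-3 is remote from the reacting carbon and is unaffected.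

**Step 6**
Reactants: 12 (3R)-5-bromo-8-methoxy-1,3-dimethyl-3,4-dihydroisoquinoline
Product: 13 (1R,3R)-5-bromo-8-methoxy-1,3-dimethyl-1,2,3,4-tetrahydroisoquinoline
Conditions: LiAlH4, AlMe3, THF, −78 → 0 °C
Reagents that add atoms: none
Why: Substrate-controlled imine reduction, in which AlMe3 complexes the nitrogen and pushes the C-3 methyl group pseudoaxial; hydride should add to C-1 and give the 1,3-trans (1R,3R) amine (known trans-selective LiAlH4/AlMe3 protocol for 1,3-dimethyl-3,4-dihydroisoquinolines).

**Step 7**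
Reactants: 13 (1R,3R)-5-bromo-8-methoxy-1,3-dimethyl-1,2,3,4-tetrahydroisoquinoline
Product: 14 (1R,3R)-5-bromo-1,3-dimethyl-1,2,3,4-tetrahydroisoquinolin-8-ol
Conditions: BBr3, CH2Cl2, −78 °C → rt; MeOH, NaHCO3 (aq)
Reagents that add atoms: none
Why: Lewis-acid cleavage of the aryl methyl ether, done here because this is the only OMe group present and the naphthalene methyl ethers that must survive arrive later.

**Step 8**
Reactants: 14 (1R,3R)-5-bromo-1,3-dimethyl-1,2,3,4-tetrahydroisoquinolin-8-ol
Product: 15 (1R,3R)-2-benzyl-8-(benzyloxy)-5-bromo-1,3-dimethyl-1,2,3,4-tetrahydroisoquinoline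
Conditions: BnBr, Cs2CO3, MeCN, 60 °C
Reagents that add atoms: benzyl bromide, BrCc1ccccc1
Why: Williamson O-alkylation of the phenoxide and SN2 N-alkylation of the secondary amine in one operation, with the flanking C-1 and C-3 methyl groups preventing quaternisation.

**Step 9**
Reactants: 15 (1R,3R)-2-benzyl-8-(benzyloxy)-5-bromo-1,3-dimethyl-1,2,3,4-tetrahydroisoquinoline
Product: 16 (1R,3R)-2-benzyl-8-(benzyloxy)-1,3-dimethyl-5-(4,4,5,5-tetramethyl-1,3,2-dioxaborolan-2-yl)-1,2,3,4-tetrahydroisoquinoline
Conditions: B2pin2, PdCl2(dppf), KOAc, 1,4-dioxane, 90 °C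
Reagents that add atoms: bis(pinacolato)diboron, CC1(C)OB(OC1(C)C)B1OC(C)(C)C(C)(C)O1
Why: Miyaura borylation of the aryl bromide, to which benzyl ether and tertiary amine are inert.

**Step 10**
Reactants: 17 2-methoxy-4-methylbenzoic acid
Product: 19 N,N-diethyl-2-methoxy-4-methylbenzamide, via acid chloride 18 (not isolated)
Conditions: (COCl)2, DMF (cat.), CH2Cl2, rt; then Et2NH, 0 °C → rt
Reagents that add atoms: diethylamine, CCNCC
Why: Acyl chloride formation and aminolysis give the tertiary amide that serves as directing group in step 11 and as electrophile in step 12.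

**Step 11**
Reactants: 19 N,N-diethyl-2-methoxy-4-methylbenzamide; 20 allyl bromide
Product: 23 N,N-diethyl-2-methoxy-4-methyl-6-(prop-2-en-1-yl)benzamide, via aryllithium 21 (not isolated), via arylmagnesium bromide 22 (not isolated)
Conditions: s-BuLi, TMEDA, THF, −78 °C; MgBr2·OEt2, −78 → 0 °C; then 20, 0 °C → rt
Reagents that add atoms: none
Why: Directed ortho-metalation, in which the amide directs s-BuLi to its only free ortho position and transmetalation to magnesium before allylation avoids proton transfer from the acidic aryl–allyl CH2 of the product.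

**Step 12**
Reactants: 23 N,N-diethyl-2-methoxy-4-methyl-6-(prop-2-en-1-yl)benzamide
Product: 24 8-methoxy-6-methylnaphthalen-1-ol
Conditions: LiN(iPr)2, THF, −78 °C → rt; NH4Cl (aq)
Reagents that add atoms: none
Why: Anionic benzannulation of an o-allylbenzamide, in which deprotonation of the benzylic/allylic CH2 gives a delocalised anion whose terminal carbon attacks the amide carbonyl (6-exo-trig), and loss of LiNEt2 with tautomerisation gives the new phenolic ring from the open chain.

**Step 13**
Reactants: 24 8-methoxy-6-methylnaphthalen-1-ol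
Product: 25 2-bromo-8-methoxy-6-methylnaphthalen-1-ol
Conditions: NBS, iPr2NH (10 mol%), CH2Cl2, 0 °C
Reagents that add atoms: N-bromosuccinimide, O=C1CCC(=O)N1Br
Why: Amine-catalysed ortho-bromination of a phenol, in which the N-bromoamine formed in the flask is hydrogen-bonded to the OH group and should deliver bromine to C-2 in preference to the para position.

**Step 14**
Reactants: 25 2-bromo-8-methoxy-6-methylnaphthalen-1-ol
Product: 26 2-bromo-4-chloro-8-methoxy-6-methylnaphthalen-1-ol
Conditions: NCS, MeCN, 0 °C → rt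
Reagents that add atoms: N-chlorosuccinimide, O=C1CCC(=O)N1Cl
Why: Electrophilic aromatic chlorination, which with the ortho position occupied should go to C-4, para to the free OH and far more activated than any position of the anisole ring.

**Step 15**
Reactants: 26 2-bromo-4-chloro-8-methoxy-6-methylnaphthalen-1-ol
Product: 27 1-(benzyloxy)-2-bromo-4-chloro-8-methoxy-6-methylnaphthalene
Conditions: BnBr, K2CO3, DMF, 50 °C
Reagents that add atoms: benzyl bromide, BrCc1ccccc1
Why: Williamson ether synthesis on the naphtholate.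

**Step 16**
Reactants: 25 2-bromo-8-methoxy-6-methylnaphthalen-1-ol
Product: 28 1-(benzyloxy)-2-bromo-8-methoxy-6-methylnaphthalene
Conditions: BnBr, K2CO3, DMF, 50 °C
Reagents that add atoms: benzyl bromide, BrCc1ccccc1
Why: Williamson ether synthesis, which also removes the strong para-directing effect of the free OH before the next halogenation.

**Step 17**
Reactants: 28 1-(benzyloxy)-2-bromo-8-methoxy-6-methylnaphthalene
Product: 29 1-(benzyloxy)-2-bromo-5-chloro-8-methoxy-6-methylnaphthalene
Conditions: NCS, DMF, rt → 40 °C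
Reagents that add atoms: N-chlorosuccinimide, O=C1CCC(=O)N1Cl
Why: Electrophilic aromatic chlorination, in which the benzyloxy group is twisted out of conjugation by its two neighbours and its ring is deactivated by bromine, so the most nucleophilic carbon should be C-5, para to OMe and ortho to methyl (the position at which 1,8-dialkoxy-3-methylnaphthalenes are halogenated).

**Step 18**
Reactants: 29 1-(benzyloxy)-2-bromo-5-chloro-8-methoxy-6-methylnaphthalene
Product: 30 2-[1-(benzyloxy)-5-chloro-8-methoxy-6-methylnaphthalen-2-yl]-4,4,5,5-tetramethyl-1,3,2-dioxaborolane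
Conditions: B2pin2, PdCl2(dppf), KOAc, 1,4-dioxane, 80 °C
Reagents that add atoms: bis(pinacolato)diboron, CC1(C)OB(OC1(C)C)B1OC(C)(C)C(C)(C)O1
Why: Miyaura borylation, in which the C–Br bond undergoes oxidative addition much faster than the hindered, electron-rich C–Cl bond with this catalyst.

**Step 19**
Reactants: 27 1-(benzyloxy)-2-bromo-4-chloro-8-methoxy-6-methylnaphthalene; 30 2-[1-(benzyloxy)-5-chloro-8-methoxy-6-methylnaphthalen-2-yl]-4,4,5,5-tetramethyl-1,3,2-dioxaborolane
Product: 31 1,1'-bis(benzyloxy)-4,5'-dichloro-8,8'-dimethoxy-6,6'-dimethyl-2,2'-binaphthalene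
Conditions: Pd(PPh3)4, Na2CO3 (aq), DME, 85 °C
Reagents that add atoms: none
Why: Suzuki–Miyaura coupling, in which Pd(PPh3)4 inserts into the C–Br bond but not into the aryl chlorides, so only the central biaryl bond should form.

**Step 20**
Reactants: 31 1,1'-bis(benzyloxy)-4,5'-dichloro-8,8'-dimethoxy-6,6'-dimethyl-2,2'-binaphthalene; 16 (1R,3R)-2-benzyl-8-(benzyloxy)-1,3-dimethyl-5-(4,4,5,5-tetramethyl-1,3,2-dioxaborolan-2-yl)-1,2,3,4-tetrahydroisoquinoline (two equivalents)
Product: 32 1,1'-bis(benzyloxy)-4,5'-bis[(1R,3R)-2-benzyl-8-(benzyloxy)-1,3-dimethyl-1,2,3,4-tetrahydroisoquinolin-5-yl]-8,8'-dimethoxy-6,6'-dimethyl-2,2'-binaphthalene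
Conditions: Pd(OAc)2, SPhos, K3PO4, toluene/H2O, 100 °C
Reagents that add atoms: none
Why: Double Suzuki–Miyaura coupling of aryl chlorides with a bulky, electron-rich dialkylbiarylphosphine that allows oxidative addition into hindered aryl chlorides and formation of tri-ortho-substituted biaryls, so both heterocycles should be attached in one operation.

**Step 21**
Reactants: 32 1,1'-bis(benzyloxy)-4,5'-bis[(1R,3R)-2-benzyl-8-(benzyloxy)-1,3-dimethyl-1,2,3,4-tetrahydroisoquinolin-5-yl]-8,8'-dimethoxy-6,6'-dimethyl-2,2'-binaphthalene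
Product: 33 4,5'-bis[(1R,3R)-8-hydroxy-1,3-dimethyl-1,2,3,4-tetrahydroisoquinolin-5-yl]-8,8'-dimethoxy-6,6'-dimethyl-2,2'-binaphthalene-1,1'-diol (CNP0077060.1)
Conditions: H2 (1 atm), 10% Pd/C, MeOH/CH2Cl2, rt
Reagents that add atoms: none
Why: Hydrogenolysis of the four O-benzyl and two N-benzyl groups, which should leave the four stereocentres, the methyl ethers and the naphthalene rings untouched.

**Compound list**
1 | (4S)-4-benzyl-3-propanoyl-1,3-oxazolidin-2-one | CCC(=O)N1[C@@H](Cc2ccccc2)COC1=O | starting material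
2 | 1-bromo-2-(bromomethyl)-4-methoxybenzene | COc1ccc(Br)c(CBr)c1 | starting material
3 | sodium (Z)-enolate of 1 (not isolated) | C/C=C(\[O-])N1[C@@H](Cc2ccccc2)COC1=O.[Na+] | intermediate
4 | (4S)-4-benzyl-3-[(2R)-3-(2-bromo-5-methoxyphenyl)-2-methylpropanoyl]-1,3-oxazolidin-2-one | C[C@H](Cc1cc(OC)ccc1Br)C(=O)N1[C@@H](Cc2ccccc2)COC1=O | intermediate
5 | lithium (2R)-3-(2-bromo-5-methoxyphenyl)-2-methylpropaneperoxoate (not isolated) | C[C@H](Cc1cc(OC)ccc1Br)C(=O)O[O-].[Li+] | intermediate
6 | (2R)-3-(2-bromo-5-methoxyphenyl)-2-methylpropanoic acid | C[C@H](Cc1cc(OC)ccc1Br)C(=O)O | intermediate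
7 | (2R)-3-(2-bromo-5-methoxyphenyl)-2-methylpropanoyl chloride (not isolated) | C[C@H](Cc1cc(OC)ccc1Br)C(Cl)=O | intermediate
8 | (2R)-4-bromo-7-methoxy-2-methyl-2,3-dihydro-1H-inden-1-one | COc1ccc(Br)c2c1C(=O)[C@H](C)C2 | intermediate
9 | (2R)-1-azido-4-bromo-7-methoxy-2-methyl-2,3-dihydro-1H-inden-1-ol (C-1 undefined, not isolated) | COc1ccc(Br)c2c1C(O)(N=[N+]=[N-])[C@H](C)C2 | intermediate
10 | (3R)-5-bromo-8-methoxy-3-methyl-3,4-dihydroisoquinolin-1(2H)-one | COc1ccc(Br)c2c1C(=O)N[C@H](C)C2 | intermediate
11 | (3R)-5-bromo-8-methoxy-3-methyl-3,4-dihydroisoquinolin-1-yl trifluoromethanesulfonate (not isolated) | COc1ccc(Br)c2c1C(OS(=O)(=O)C(F)(F)F)=N[C@H](C)C2 | intermediate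
12 | (3R)-5-bromo-8-methoxy-1,3-dimethyl-3,4-dihydroisoquinoline | COc1ccc(Br)c2c1C(C)=N[C@H](C)C2 | intermediate
13 | (1R,3R)-5-bromo-8-methoxy-1,3-dimethyl-1,2,3,4-tetrahydroisoquinoline | Brc1ccc(OC)c2c1C[C@@H](C)N[C@@H]2C | intermediate
14 | (1R,3R)-5-bromo-1,3-dimethyl-1,2,3,4-tetrahydroisoquinolin-8-ol | Brc1ccc(O)c2c1C[C@@H](C)N[C@@H]2C | intermediate
15 | (1R,3R)-2-benzyl-8-(benzyloxy)-5-bromo-1,3-dimethyl-1,2,3,4-tetrahydroisoquinoline | Brc1ccc(OCc3ccccc3)c2c1C[C@@H](C)N(Cc4ccccc4)[C@@H]2C | intermediate
16 | (1R,3R)-2-benzyl-8-(benzyloxy)-1,3-dimethyl-5-(4,4,5,5-tetramethyl-1,3,2-dioxaborolan-2-yl)-1,2,3,4-tetrahydroisoquinoline | CC1(C)OB(OC1(C)C)c1ccc(OCc3ccccc3)c2c1C[C@@H](C)N(Cc4ccccc4)[C@@H]2C | intermediate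
17 | 2-methoxy-4-methylbenzoic acid | COc1cc(C)ccc1C(=O)O | starting material
18 | 2-methoxy-4-methylbenzoyl chloride (not isolated) | COc1cc(C)ccc1C(Cl)=O | intermediate
19 | N,N-diethyl-2-methoxy-4-methylbenzamide | CCN(CC)C(=O)c1ccc(C)cc1OC | intermediate
20 | allyl bromide (3-bromoprop-1-ene) | C=CCBr | starting material
21 | [2-(diethylcarbamoyl)-3-methoxy-5-methylphenyl]lithium (not isolated) | [Li]c1cc(C)cc(OC)c1C(=O)N(CC)CC | intermediate
22 | [2-(diethylcarbamoyl)-3-methoxy-5-methylphenyl]magnesium bromide (not isolated) | Br[Mg]c1cc(C)cc(OC)c1C(=O)N(CC)CC | intermediate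
23 | N,N-diethyl-2-methoxy-4-methyl-6-(prop-2-en-1-yl)benzamide | C=CCc1cc(C)cc(OC)c1C(=O)N(CC)CC | intermediate
24 | 8-methoxy-6-methylnaphthalen-1-ol | COc1cc(C)cc2cccc(O)c12 | intermediate
25 | 2-bromo-8-methoxy-6-methylnaphthalen-1-ol | COc1cc(C)cc2ccc(Br)c(O)c12 | intermediate
26 | 2-bromo-4-chloro-8-methoxy-6-methylnaphthalen-1-ol | COc1cc(C)cc2c(Cl)cc(Br)c(O)c12 | intermediate
27 | 1-(benzyloxy)-2-bromo-4-chloro-8-methoxy-6-methylnaphthalene | COc1cc(C)cc2c(Cl)cc(Br)c(OCc3ccccc3)c12 | intermediate
28 | 1-(benzyloxy)-2-bromo-8-methoxy-6-methylnaphthalene | COc1cc(C)cc2ccc(Br)c(OCc3ccccc3)c12 | intermediate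
29 | 1-(benzyloxy)-2-bromo-5-chloro-8-methoxy-6-methylnaphthalene | COc1cc(C)c(Cl)c2ccc(Br)c(OCc3ccccc3)c12 | intermediate
30 | 2-[1-(benzyloxy)-5-chloro-8-methoxy-6-methylnaphthalen-2-yl]-4,4,5,5-tetramethyl-1,3,2-dioxaborolane | COc1cc(C)c(Cl)c2ccc(B3OC(C)(C)C(C)(C)O3)c(OCc4ccccc4)c12 | intermediate
31 | 1,1'-bis(benzyloxy)-4,5'-dichloro-8,8'-dimethoxy-6,6'-dimethyl-2,2'-binaphthalene | COc1cc(C)cc2c(Cl)cc(-c3ccc4c(Cl)c(C)cc(OC)c4c3OCc3ccccc3)c(OCc3ccccc3)c12 | intermediate
32 | 1,1'-bis(benzyloxy)-4,5'-bis[(1R,3R)-2-benzyl-8-(benzyloxy)-1,3-dimethyl-1,2,3,4-tetrahydroisoquinolin-5-yl]-8,8'-dimethoxy-6,6'-dimethyl-2,2'-binaphthalene | COc1cc(C)cc2c(-c3ccc(OCc4ccccc4)c4c3C[C@@H](C)N(Cc3ccccc3)[C@@H]4C)cc(-c3ccc4c(-c5ccc(OCc6ccccc6)c6c5C[C@@H](C)N(Cc5ccccc5)[C@@H]6C)c(C)cc(OC)c4c3OCc3ccccc3)c(OCc3ccccc3)c12 | intermediate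
33 | 4,5'-bis[(1R,3R)-8-hydroxy-1,3-dimethyl-1,2,3,4-tetrahydroisoquinolin-5-yl]-8,8'-dimethoxy-6,6'-dimethyl-2,2'-binaphthalene-1,1'-diol (CNP0077060.1) | COc1cc(C)cc2c(-c3ccc(O)c4c3C[C@@H](C)N[C@@H]4C)cc(-c3ccc4c(-c5ccc(O)c6c5C[C@@H](C)N[C@@H]6C)c(C)cc(OC)c4c3O)c(O)c12 | target

**Summary**
Total step count: 21. Longest linear sequence: 11 steps (steps 1–9, 20, 21).

Steps most likely to fail:

1. Step 4. The ortho-methoxy group raises the migratory aptitude of the aryl carbon, so aryl migration (to the isomeric quinolinone) may compete with the wanted alkyl migration, and the α-centre may partly racemise by acid-catalysed enolisation before azide adds. Fallback by ring closure in place of ring expansion: from acid 6, Curtius rearrangement ((PhO)2P(O)N3, Et3N, toluene, 80 °C) should proceed through (2R)-3-(2-bromo-5-methoxyphenyl)-2-methylpropanoyl azide F1 to 1-bromo-2-[(2R)-2-isocyanatopropyl]-4-methoxybenzene F2 with retention. Addition of MeMgBr to the isocyanate should give N-[(2R)-1-(2-bromo-5-methoxyphenyl)propan-2-yl]acetamide F3, and Bischler–Napieralski cyclisation (POCl3, MeCN, reflux) at the only free ortho position returns to the route at imine 12.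

2. Step 17. Chlorination may lack positional selectivity (attack para to the benzyloxy group at C-4, or double chlorination). Fallback with an electron-poor oxygen substituent in place of the ether: from 25, acetylation (Ac2O, pyridine) should give 2-bromo-8-methoxy-6-methylnaphthalen-1-yl acetate F4, whose oxygen-bearing ring is deactivated. Chlorination with NCS should then give 2-bromo-5-chloro-8-methoxy-6-methylnaphthalen-1-yl acetate F5, methanolysis (K2CO3, MeOH) 2-bromo-5-chloro-8-methoxy-6-methylnaphthalen-1-ol F6, and benzylation (BnBr, K2CO3, DMF) returns to the route at 29.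

3. Step 20. Oxidative addition at the chloride flanked by a methyl group and a peri hydrogen may stall, or boronate 16 may protodeboronate, leaving mono-coupled material. Fallback with the roles of the partners exchanged: from 31, double Miyaura borylation (B2pin2, Pd(OAc)2, XPhos, KOAc, 1,4-dioxane, 110 °C) should give 2,2'-{1,1'-bis(benzyloxy)-8,8'-dimethoxy-6,6'-dimethyl-[2,2'-binaphthalene]-4,5'-diyl}bis(4,4,5,5-tetramethyl-1,3,2-dioxaborolane) F7. Its coupling with two equivalents of the more reactive aryl bromide 15 (Pd(OAc)2, SPhos, K3PO4, toluene/H2O, 100 °C) returns to the route at 32.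

**Further compounds**
F1 | step 4 | (2R)-3-(2-bromo-5-methoxyphenyl)-2-methylpropanoyl azide | C[C@H](Cc1cc(OC)ccc1Br)C(=O)N=[N+]=[N-]
F2 | step 4 | 1-bromo-2-[(2R)-2-isocyanatopropyl]-4-methoxybenzene | C[C@H](Cc1cc(OC)ccc1Br)N=C=O
F3 | step 4 | N-[(2R)-1-(2-bromo-5-methoxyphenyl)propan-2-yl]acetamide | C[C@H](Cc1cc(OC)ccc1Br)NC(C)=O
F4 | step 17 | 2-bromo-8-methoxy-6-methylnaphthalen-1-yl acetate | COc1cc(C)cc2ccc(Br)c(OC(C)=O)c12
F5 | step 17 | 2-bromo-5-chloro-8-methoxy-6-methylnaphthalen-1-yl acetate | COc1cc(C)c(Cl)c2ccc(Br)c(OC(C)=O)c12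
F6 | step 17 | 2-bromo-5-chloro-8-methoxy-6-methylnaphthalen-1-ol | COc1cc(C)c(Cl)c2ccc(Br)c(O)c12
F7 | step 20 | 2,2'-{1,1'-bis(benzyloxy)-8,8'-dimethoxy-6,6'-dimethyl-[2,2'-binaphthalene]-4,5'-diyl}bis(4,4,5,5-tetramethyl-1,3,2-dioxaborolane) | COc1cc(C)cc2c(B3OC(C)(C)C(C)(C)O3)cc(-c3ccc4c(B5OC(C)(C)C(C)(C)O5)c(C)cc(OC)c4c3OCc3ccccc3)c(OCc3ccccc3)c12
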